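A direct plan would lithiate the pentaalkoxybenzene A1 and acylate it to the chloromethyl ketone A2, join A2 to the ring-B aldehyde A3 by carbene-catalysed acylation to give the 1,3-diketone A4, and end with hydrogenolysis and cyclodehydration. Its weakest steps would be the carbene-catalysed displacement of chloride from A2, which would lack close precedent and compete with benzoin condensation and enolisation; the lithiation of A1 between two benzyloxy groups, where benzylic deprotonation and Wittig rearrangement would interfere; and the placing and removal of four benzyl ethers, which would add length without adding complexity.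

The route rests on the C2–C1' bond, formed between an unprotected chromone that already holds rings A and C and a ring-B boronate. Both partners enter through C–H bonds: C5–H of 2,3-dimethoxyphenol, the only position of that ring without an ortho substituent, is borylated under steric control and becomes C1', and C2–H of 5,7-dihydroxychromone, the β-carbon of the ring-C enone, is arylated by an oxidative boron Heck reaction. One operation thus gives the whole flavone skeleton with the 3'-hydroxy-4',5'-dimethoxy pattern in place. The equivalent C6–H and C8–H of ring A are then turned into methoxy groups on the flavone itself. No acyl anion step, aryllithium or protecting group is needed.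

Key step: step 2

Remark: 2,3-dimethoxyphenol and 5,7-dihydroxychromone are taken as commercial starting materials.

Step 1
Reactants: 1 2,3-dimethoxyphenol
Product: 4 2,3-dimethoxy-5-(4,4,5,5-tetramethyl-1,3,2-dioxaborolan-2-yl)phenol, via aryloxyborane 2 (not isolated), via C-borylated aryloxyborane 3 (not isolated)
Conditions: HBpin (2.5 equiv), [Ir(OMe)(cod)]2 (1.5 mol %), 4,4'-di-tert-butyl-2,2'-bipyridine (3 mol %), THF, rt to 70 °C (H2 vented); then MeOH, rt
Reagents that add atoms: pinacolborane, B1OC(C)(C)C(C)(C)O1
Why: Iridium-catalysed aromatic C–H borylation, in which the phenol is first masked in the flask as its O-boryl ether 2 and the sterically governed iridium tris(boryl) catalyst should then borylate C5–H, the only ring C–H with no ortho substituent, before methanol cleaves the O–B bond of 3.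

Step 2
Reactants: 4 2,3-dimethoxy-5-(4,4,5,5-tetramethyl-1,3,2-dioxaborolan-2-yl)phenol; 5 5,7-dihydroxy-4H-chromen-4-one (5,7-dihydroxychromone)
Product: 7 apometzgerin (5,7-dihydroxy-2-(3-hydroxy-4,5-dimethoxyphenyl)-4H-chromen-4-one), via racemic flavanone 6 (not isolated)
Conditions: Pd(O2CCF3)2 (10 mol %), 5-nitro-1,10-phenanthroline (12 mol %), O2 (1 atm), DMSO–H2O (10:1), 90 °C; 4 (1.8 equiv) added in portions
Reagents that add atoms: none
Why: Transmetalation moves the aryl group of 4 from boron to divalent palladium, and the aryl–palladium species adds across C2=C3 of 5 with the aryl group at C2, the β-carbon of the ring-C vinylogous ester, to give a palladium enolate. Protonation of this enolate gives flavanone 6, which the same catalyst dehydrogenates by enolate formation and β-hydride elimination, and O2 returns the zerovalent palladium to the divalent state. The closest known reaction type is the oxidative boron Heck reaction of chromones with arylboronic acids (conjugate addition followed by aerobic dehydrogenation). No ring is closed, since ring C is already present in 5 and only the C2–C1' bond is formed; the C2 stereocentre of 6 is transient, is not controlled and is erased by the dehydrogenation. The selectivity needed is C2 over C3 and arylation over attack on the three free phenols: the polarity of the enone makes C2 the only electrophilic C–H carbon, the hydrogen bond from 5-OH to the C4 carbonyl raises that electrophilicity, and the absence of base keeps the phenols protonated and unreactive.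

Step 3
Reactants: 7 apometzgerin
Product: 8 6,8-dibromo-5,7-dihydroxy-2-(3-hydroxy-4,5-dimethoxyphenyl)-4H-chromen-4-one
Conditions: NBS (2.0 equiv, in portions), DMF, −20 to 0 °C, dark
Reagents that add atoms: N-bromosuccinimide, O=C1CCC(=O)N1Br
Why: Electrophilic aromatic bromination, in which C6 and C8 of ring A, each ortho or para to three oxygen substituents (5-OH, 7-OH and O1), should react far faster than ring B, which carries a single phenol and sits on the electron-poor C2, or than the enone carbon C3.

Step 4
Reactants: 8 6,8-dibromo-5,7-dihydroxy-2-(3-hydroxy-4,5-dimethoxyphenyl)-4H-chromen-4-one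
Product: 9 scaposin (5,7-dihydroxy-2-(3-hydroxy-4,5-dimethoxyphenyl)-6,8-dimethoxy-4H-chromen-4-one)
Conditions: NaOMe (25% in MeOH, 12 equiv), CuBr (0.5 equiv), DMF, 110 °C, N2 (degassed); then cold 1 M HCl
Reagents that add atoms: sodium methoxide, C[O-].[Na+]
Why: Copper-mediated Ullmann-type methoxylation, a substitution known to proceed on 6,8-dibromo-5,7-dihydroxyflavones with the phenols free, should replace both bromines, and because ring A is symmetric about the C4a–C7 axis any base-induced opening and reclosure of ring C (Wessely–Moser rearrangement) leads to the same product; no stereocentre is present.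

**Compound list**
1 | 2,3-dimethoxyphenol | COc1cccc(O)c1OC | starting material
2 | 2-(2,3-dimethoxyphenoxy)-4,4,5,5-tetramethyl-1,3,2-dioxaborolane | COc1cccc(OB2OC(C)(C)C(C)(C)O2)c1OC | intermediate
3 | 2-[2,3-dimethoxy-5-(4,4,5,5-tetramethyl-1,3,2-dioxaborolan-2-yl)phenoxy]-4,4,5,5-tetramethyl-1,3,2-dioxaborolane | COc1cc(B2OC(C)(C)C(C)(C)O2)cc(OB2OC(C)(C)C(C)(C)O2)c1OC | intermediate
4 | 2,3-dimethoxy-5-(4,4,5,5-tetramethyl-1,3,2-dioxaborolan-2-yl)phenol | COc1cc(B2OC(C)(C)C(C)(C)O2)cc(O)c1OC | intermediate
5 | 5,7-dihydroxy-4H-chromen-4-one (5,7-dihydroxychromone) | O=c1ccoc2cc(O)cc(O)c12 | starting material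
6 | 5,7-dihydroxy-2-(3-hydroxy-4,5-dimethoxyphenyl)-2,3-dihydro-4H-chromen-4-one (racemic) | COc1cc(C2CC(=O)c3c(O)cc(O)cc3O2)cc(O)c1OC | intermediate
7 | apometzgerin, 5,7-dihydroxy-2-(3-hydroxy-4,5-dimethoxyphenyl)-4H-chromen-4-one | COc1cc(-c2cc(=O)c3c(O)cc(O)cc3o2)cc(O)c1OC | intermediate
8 | 6,8-dibromo-5,7-dihydroxy-2-(3-hydroxy-4,5-dimethoxyphenyl)-4H-chromen-4-one | COc1cc(-c2cc(=O)c3c(O)c(Br)c(O)c(Br)c3o2)cc(O)c1OC | intermediate
9 | scaposin, 5,7-dihydroxy-2-(3-hydroxy-4,5-dimethoxyphenyl)-6,8-dimethoxy-4H-chromen-4-one (achiral) | COc1cc(-c2cc(=O)c3c(O)c(OC)c(O)c(OC)c3o2)cc(O)c1OC | target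

Total steps: 4. Longest linear sequence: 4 steps (1 → 4 → 7 → 8 → 9).

Steps most likely to fail, each with a fallback:

Step 2. The chelating 5-hydroxy-4-oxo unit and the free phenols may bind divalent palladium and stall turnover, and the boronate may be lost by protodeboronation, homocoupling or oxidation before it adds. The fallback sets out from 5 and comes back at 7. It separates the C–C bond formation from the oxidation and removes the chelating phenols.
- Chromone 5 would be treated with MOMCl and NaH in DMF to give 5,7-bis(methoxymethoxy)-4H-chromen-4-one F1.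
- A redox-neutral Hayashi–Miyaura 1,4-addition of 4 with [Rh(OH)(cod)]2 in dioxane–H2O at 60 °C would give racemic 2-(3-hydroxy-4,5-dimethoxyphenyl)-5,7-bis(methoxymethoxy)-2,3-dihydro-4H-chromen-4-one F2.
- Aerobic dehydrogenation with Pd(O2CCF3)2 in DMSO under O2 would give 2-(3-hydroxy-4,5-dimethoxyphenyl)-5,7-bis(methoxymethoxy)-4H-chromen-4-one F3.
- HCl in MeOH would then cleave both acetals to give 7.

Step 3. Bromination may spill over to ring B, ortho or para to the 3'-hydroxyl, or go past the dibromo stage, so that ring A is not halogenated cleanly. The fallback sets out from 5 and comes back at 9. It puts the ring-A methoxy groups in place before ring B is attached.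
- Chromone 5 would be brominated with NBS (2 equiv) in DMF to give 6,8-dibromo-5,7-dihydroxy-4H-chromen-4-one F4.
- NaOMe and CuBr in DMF at 110 °C, followed by an acidic work-up that recloses any opened pyranone, would give 5,7-dihydroxy-6,8-dimethoxy-4H-chromen-4-one F5.
- The oxidative boron Heck coupling of F5 with 4 under the conditions of step 2 would pass through racemic 5,7-dihydroxy-2-(3-hydroxy-4,5-dimethoxyphenyl)-6,8-dimethoxy-2,3-dihydro-4H-chromen-4-one F6 and give 9 directly.

Step 4. The substitution may stall after the first bromine at the crowded, electron-rich triphenoxide, hydrodebromination may take over, or the polyanion may be oxidised by traces of air. The fallback sets out from 8 and comes back at 9. It replaces the copper-mediated substitution on the polyanion by a palladium-catalysed C–O coupling on a neutral, protected substrate.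
- Dibromide 8 would be treated with MOMCl and NaH in DMF to give 6,8-dibromo-2-[3,4-dimethoxy-5-(methoxymethoxy)phenyl]-5,7-bis(methoxymethoxy)-4H-chromen-4-one F7.
- Buchwald–Hartwig-type etherification with MeOH, Pd2(dba)3, tBuBrettPhos and Cs2CO3 in toluene at 80 °C would give 2-[3,4-dimethoxy-5-(methoxymethoxy)phenyl]-6,8-dimethoxy-5,7-bis(methoxymethoxy)-4H-chromen-4-one F8.
- HCl in MeOH would remove the three acetals to give 9.

**Further compounds**
F1 | step 2 | 5,7-bis(methoxymethoxy)-4H-chromen-4-one | COCOc1cc(OCOC)c2c(=O)ccoc2c1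
F2 | step 2 | 2-(3-hydroxy-4,5-dimethoxyphenyl)-5,7-bis(methoxymethoxy)-2,3-dihydro-4H-chromen-4-one (racemic) | COCOc1cc(OCOC)c2c(c1)OC(c1cc(O)c(OC)c(OC)c1)CC2=O
F3 | step 2 | 2-(3-hydroxy-4,5-dimethoxyphenyl)-5,7-bis(methoxymethoxy)-4H-chromen-4-one | COCOc1cc(OCOC)c2c(=O)cc(-c3cc(O)c(OC)c(OC)c3)oc2c1
F4 | step 3 | 6,8-dibromo-5,7-dihydroxy-4H-chromen-4-one | O=c1ccoc2c(Br)c(O)c(Br)c(O)c12
F5 | step 3 | 5,7-dihydroxy-6,8-dimethoxy-4H-chromen-4-one | COc1c(O)c(OC)c2occc(=O)c2c1O
F6 | step 3 | 5,7-dihydroxy-2-(3-hydroxy-4,5-dimethoxyphenyl)-6,8-dimethoxy-2,3-dihydro-4H-chromen-4-one (racemic) | COc1cc(C2CC(=O)c3c(O)c(OC)c(O)c(OC)c3O2)cc(O)c1OC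
F7 | step 4 | 6,8-dibromo-2-[3,4-dimethoxy-5-(methoxymethoxy)phenyl]-5,7-bis(methoxymethoxy)-4H-chromen-4-one | COCOc1cc(-c2cc(=O)c3c(OCOC)c(Br)c(OCOC)c(Br)c3o2)cc(OC)c1OC
F8 | step 4 | 2-[3,4-dimethoxy-5-(methoxymethoxy)phenyl]-6,8-dimethoxy-5,7-bis(methoxymethoxy)-4H-chromen-4-one | COCOc1cc(-c2cc(=O)c3c(OCOC)c(OC)c(OCOC)c(OC)c3o2)cc(OC)c1OC
A1 | direct plan | 1,3,5-tris(benzyloxy)-2,4-dimethoxybenzene | COc1c(OCc2ccccc2)cc(OCc2ccccc2)c(OC)c1OCc1ccccc1
A2 | direct plan | 2-chloro-1-[2,4,6-tris(benzyloxy)-3,5-dimethoxyphenyl]ethan-1-one | COc1c(OCc2ccccc2)c(C(=O)CCl)c(OCc2ccccc2)c(OC)c1OCc1ccccc1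
A3 | direct plan | 3-(benzyloxy)-4,5-dimethoxybenzaldehyde | COc1cc(C=O)cc(OCc2ccccc2)c1OC
A4 | direct plan | 1-[3-(benzyloxy)-4,5-dimethoxyphenyl]-3-[2,4,6-tris(benzyloxy)-3,5-dimethoxyphenyl]propane-1,3-dione | COc1cc(C(=O)CC(=O)c2c(OCc3ccccc3)c(OC)c(OCc3ccccc3)c(OC)c2OCc2ccccc2)cc(OCc2ccccc2)c1OC
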